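**Plan**

1. Retrosynthesis: cleave the aroyl C–O bond, take the C6=C7 enone back to a C8 ketone and the C4 carbinol back to a ketone, then cut C5–C6 and C3a–C8a of the trans-fused hydroazulene together (retro-(4+3)); both rings open to one acyclic chain.
2. Enabling feature: in the seven-membered ring the oxygenated C4 lies between C3a and C5 (an oxyallyl unit C3a–C4–C5) and faces the unit C6–C7–C8(=O)–C8a (a 2-oxydiene). C1–C2–C3 of the five-membered ring is a three-atom tether from C8a to C3a, and the C3 tertiary alcohol next to C3a can be the oxygen of an oxirane whose opening releases the oxyallyl cation.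
3. Forward: the chain is joined by a B-alkyl Suzuki–Miyaura coupling (C2–C3 bond), epoxidised, its ends turned into an epoxy methyl ketone and a propenyl ketone, and both are enol-silylated. Both rings then arise in one step (five-membered through C3a–C8a, seven-membered through C5–C6).
4. Stereochemistry: C3 from Sharpless epoxidation of an (E)-allylic alcohol; C3a by inversion at the oxirane carbon in the cycloaddition; C8a from the extended, trans-fusing ring-closure topology; C4 by hydride delivery directed by the C3 hydroxyl.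
5. End game: desilylation, directed reduction, acylation of the secondary alcohol only, dehydrogenation to the C6=C7 enone.

Key step: step 11

Remark (assumption on the chemistry): bicyclic compounds carry the azulene numbering of the target. The methyl-bearing carbon that becomes C8a is racemic in 6–15, the carbinol carbon of 13 and 14 is a mixture, the enol ether of 16 is a mixture of geometrical isomers and C6 is a mixture in 17–21; all of these are erased or converge, so the SMILES leave them open.

**Route**

Step 1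
Reactants: 1 3-methylbut-1-yne
Product: 3 4-methylpent-2-yn-1-ol, via lithium acetylide 2 (not isolated)
Conditions: n-BuLi, THF, −78 °C; then (CH2O)n, −78 °C to rt; H2O
Reagents that add atoms: formaldehyde, used as paraformaldehyde (C=O)
Why: Deprotonation of the terminal alkyne and addition of the acetylide to formaldehyde (acetylide hydroxymethylation) is a standard route to a propargylic alcohol; no stereocentre is formed.

Step 2
Reactants: 3 4-methylpent-2-yn-1-ol
Product: 5 (2Z)-3-iodo-4-methylpent-2-en-1-ol, via cyclic alkenylalanate 4 (not isolated)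
Conditions: NaAlH2(OCH2CH2OCH3)2, THF, 0 °C to rt; then I2, THF, −78 °C
Reagents that add atoms: iodine (II)
Why: Hydroxyl-directed trans-hydroalumination places aluminium on C3 in a five-membered alkenylalanate, and iodinolysis with retention should give the (Z)-3-iodoallylic alcohol, which fixes the geometry of the later trisubstituted alkene.

Step 3
Reactants: 6 2-methylbut-3-enoic acid (racemic)
Product: 8 N-methoxy-N,2-dimethylbut-3-enamide, via acyl imidazole 7 (not isolated)
Conditions: 1,1′-carbonyldiimidazole, CH2Cl2, 0 °C; then MeNH(OMe)·HCl, 0 °C to rt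
Reagents that add atoms: N,O-dimethylhydroxylamine hydrochloride (CNOC.Cl)
Why: Acyl-imidazole activation and aminolysis (Weinreb amide formation) are mild enough that the β,γ-double bond should not move into conjugation; the racemic α-carbon is erased in step 10.

Step 4
Reactants: 8 N-methoxy-N,2-dimethylbut-3-enamide; 5 (2Z)-3-iodo-4-methylpent-2-en-1-ol
Product: 10 (5E)-7-hydroxy-N-methoxy-N,2-dimethyl-5-(propan-2-yl)hept-5-enamide, via alkylborane 9 (not isolated)
Conditions: 9-BBN, THF, 0 °C to rt; then 5, Pd(dppf)Cl2 (cat.), AsPh3, Cs2CO3, DMF/THF/H2O, rt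
Reagents that add atoms: none
Why: Anti-Markovnikov hydroboration of the terminal alkene followed by B-alkyl Suzuki–Miyaura coupling proceeds with retention at the vinyl iodide and tolerates the free hydroxyl and the amide, so the new chain should end up cis to CH2OH and the isopropyl group trans.

Step 5
Reactants: 10 (5E)-7-hydroxy-N-methoxy-N,2-dimethyl-5-(propan-2-yl)hept-5-enamide
Product: 11 4-[(2R,3R)-3-(hydroxymethyl)-2-(propan-2-yl)oxiran-2-yl]-N-methoxy-N,2-dimethylbutanamide
Conditions: Ti(OiPr)4 (cat.), D-(−)-diethyl tartrate, t-BuOOH, 4 Å molecular sieves, CH2Cl2, −20 °C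
Reagents that add atoms: tert-butyl hydroperoxide (CC(C)(C)OO)
Why: Sharpless asymmetric epoxidation of this geraniol-like (E)-allylic alcohol with the D-(−)-tartrate ligand should deliver oxygen to the face that gives the (2R,3R)-epoxy alcohol (the mirror sense of geraniol with L-(+)-tartrate), which sets the future C3 and, through later inversion, C3a.

Step 6
Reactants: 11 4-[(2R,3R)-3-(hydroxymethyl)-2-(propan-2-yl)oxiran-2-yl]-N-methoxy-N,2-dimethylbutanamide
Product: 12 4-[(2R,3S)-3-formyl-2-(propan-2-yl)oxiran-2-yl]-N-methoxy-N,2-dimethylbutanamide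
Conditions: Dess–Martin periodinane, NaHCO3, CH2Cl2, 0 °C to rt
Reagents that add atoms: none
Why: Buffered Dess–Martin oxidation of the primary epoxy alcohol should leave oxirane and amide untouched, and the oxirane carbon cannot epimerise.

Step 7
Reactants: 12 4-[(2R,3S)-3-formyl-2-(propan-2-yl)oxiran-2-yl]-N-methoxy-N,2-dimethylbutanamide
Product: 13 4-[(2R,3R)-3-(1-hydroxyethyl)-2-(propan-2-yl)oxiran-2-yl]-N-methoxy-N,2-dimethylbutanamide
Conditions: MeMgBr (1.1 equiv), THF, −78 °C; aqueous work-up
Reagents that add atoms: methylmagnesium bromide (C[Mg]Br)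
Why: Grignard addition to the strongly electrophilic α,β-epoxy aldehyde at −78 °C is much faster than attack on the N-methoxy-N-methylamide; the carbinol configuration is irrelevant because it is oxidised in step 9.

Step 8
Reactants: 13 4-[(2R,3R)-3-(1-hydroxyethyl)-2-(propan-2-yl)oxiran-2-yl]-N-methoxy-N,2-dimethylbutanamide
Product: 14 (2E)-7-[(2R,3R)-3-(1-hydroxyethyl)-2-(propan-2-yl)oxiran-2-yl]-5-methylhept-2-en-4-one
Conditions: (E)-1-bromoprop-1-ene, t-BuLi (2 equiv per bromide), Et2O, −78 °C; then 13, THF, −78 to −40 °C; cold H2O quench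
Reagents that add atoms: (E)-prop-1-en-1-yllithium (C/C=C/[Li])
Why: Weinreb ketone synthesis: the alkenyllithium (formed with retention of the E geometry) gives a chelated tetrahedral adduct that collapses to the enone only on work-up, with one equivalent of reagent consumed by the hydroxyl.

Step 9
Reactants: 14 (2E)-7-[(2R,3R)-3-(1-hydroxyethyl)-2-(propan-2-yl)oxiran-2-yl]-5-methylhept-2-en-4-one
Product: 15 (2E)-7-[(2R,3S)-3-acetyl-2-(propan-2-yl)oxiran-2-yl]-5-methylhept-2-en-4-one
Conditions: Dess–Martin periodinane, NaHCO3, CH2Cl2, 0 °C to rt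
Reagents that add atoms: none
Why: Dess–Martin oxidation of the secondary carbinol converges both carbinol epimers on the epoxy methyl ketone without touching the enone or the oxirane.

Step 10
Reactants: 15 (2E)-7-[(2R,3S)-3-acetyl-2-(propan-2-yl)oxiran-2-yl]-5-methylhept-2-en-4-one
Product: 16 (2R,3S)-2-[(5E)-3-methyl-4-(triethylsilyloxy)hepta-3,5-dien-1-yl]-2-(propan-2-yl)-3-[1-(triethylsilyloxy)ethenyl]oxirane
Conditions: LiN(iPr)2 (3 equiv) added to 15 and Et3SiCl (excess), THF, −78 °C; pentane/aq. NaHCO3 work-up, used without chromatography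
Reagents that add atoms: chlorotriethylsilane (CC[Si](Cl)(CC)CC)
Why: Kinetic silyl enol ether formation with in-situ trapping should take the methyl ketone at CH3 (the oxirane C–H is not removed) and the enone at its α′-methine (kinetic α′- and not γ-deprotonation of enones), giving the epoxy enol silane and the cross-conjugated 2-silyloxydiene at once and erasing the racemic centre.

Step 11
Reactants: 16 (2R,3S)-2-[(5E)-3-methyl-4-(triethylsilyloxy)hepta-3,5-dien-1-yl]-2-(propan-2-yl)-3-[1-(triethylsilyloxy)ethenyl]oxirane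
Product: 17 (3R,3aR,8aS)-6,8a-dimethyl-3-(propan-2-yl)-3,8-bis(triethylsilyloxy)-2,3,3a,5,6,8a-hexahydroazulen-4(1H)-one
Conditions: Et3SiOTf (10 mol%), CH2Cl2, 0.005 M, −78 °C; then Et3N
Reagents that add atoms: none
Why: Et3SiOTf silylates the oxirane oxygen; assisted by π-donation from the adjacent enol silane the C3a–O bond opens as a 2-silyloxyallyl cation equivalent, the nucleophilic carbon of the tethered 2-silyloxydiene (future C8a) bonds to C3a, the far diene terminus (C6) then bonds to the other allyl terminus (C5), and the silyl group on the new C4 carbonyl oxygen is handed back to the catalyst. The closest known reaction type is the silyl-triflate-catalysed intramolecular (4+3) cycloaddition of epoxy enol silanes with tethered dienes, a variant of the oxyallyl cation (4+3) cycloaddition; because the diene here is itself a silyl dienol ether and both bonding termini are fully substituted, an asynchronous or stepwise course (C3a–C8a bond first) is expected. The five-membered ring closes by attack on the oxirane carbon remote from the tether anchor (5-endo with respect to the oxirane, equivalent to 5-exo capture of the allyl cation terminus), and the seven-membered ring closes by a 7-endo Mukaiyama–Michael-type bond between the enol silane carbon C5 and C6 of the silyloxyallyl cation left on the diene. C3a is set by inversion at the oxirane carbon (the C–C bond forms anti to the departing oxygen, which stays on C3 as its silyl ether), so its relation to C3 follows from the alkene geometry of step 4 and the epoxidation of step 5, and the same relation (C4 arm trans to isopropyl) is the sterically preferred one if opening runs ahead of bond formation; C8a is set by which face of the enol ether bonds, and the extended arrangement with the two silyloxy-bearing arms anti across the forming bond gives the trans ring fusion. The step needs ionisation at the allylic oxirane carbon and not at the fully substituted one, secured by the enol silane and the low temperature, and trans- over cis-fusion, secured by the anti arrangement, from which only a seven-membered second ring can close because five-membered closure would need a trans-fused bicyclo[3.3.0]octane. The C6 configuration and the enol ether geometry should not matter, since C6 becomes trigonal in step 15.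

Step 12
Reactants: 17 (3R,3aR,8aS)-6,8a-dimethyl-3-(propan-2-yl)-3,8-bis(triethylsilyloxy)-2,3,3a,5,6,8a-hexahydroazulen-4(1H)-one
Product: 18 (3R,3aR,8aS)-3-hydroxy-6,8a-dimethyl-3-(propan-2-yl)octahydroazulene-4,8-dione
Conditions: HF·pyridine, pyridine, THF, 0 °C to rt
Reagents that add atoms: none
Why: Buffered fluoride protodesilylation should cleave both the silyl enol ether and the tertiary silyl ether without the base that would provoke retro-aldol cleavage of the β-hydroxy ketone or epimerisation at C3a.

Step 13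
Reactants: 18 (3R,3aR,8aS)-3-hydroxy-6,8a-dimethyl-3-(propan-2-yl)octahydroazulene-4,8-dione
Product: 19 (3R,3aS,4S,8aS)-3,4-dihydroxy-6,8a-dimethyl-3-(propan-2-yl)-2,3,3a,4,5,6,7,8a-octahydroazulen-8(1H)-one
Conditions: Me4NBH(OAc)3, AcOH/MeCN, −30 to 0 °C
Reagents that add atoms: none
Why: Evans–Saksena hydroxyl-directed reduction: the C3 hydroxyl, which in the trans-fused skeleton sits on the same face of the C4 carbonyl as the angular methyl, should exchange onto boron and deliver hydride to that face, giving the (4S) alcohol (1,3-anti diol), while the undirected C8 ketone is not reduced by the triacetoxyborohydride.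

Step 14
Reactants: 19 (3R,3aS,4S,8aS)-3,4-dihydroxy-6,8a-dimethyl-3-(propan-2-yl)-2,3,3a,4,5,6,7,8a-octahydroazulen-8(1H)-one; 20 3,4,5-trimethoxybenzoyl chloride
Product: 21 (3R,3aS,4S,8aS)-3-hydroxy-6,8a-dimethyl-8-oxo-3-(propan-2-yl)decahydroazulen-4-yl 3,4,5-trimethoxybenzoate
Conditions: Et3N, DMAP (cat.), CH2Cl2, 0 °C to rt
Reagents that add atoms: none
Why: DMAP-catalysed acylation with the acid chloride should occur at the secondary C4 hydroxyl only, the tertiary C3 hydroxyl being too hindered; no stereocentre is touched.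

Step 15
Reactants: 21 (3R,3aS,4S,8aS)-3-hydroxy-6,8a-dimethyl-8-oxo-3-(propan-2-yl)decahydroazulen-4-yl 3,4,5-trimethoxybenzoate
Product: 22 (3R,3aS,4S,8aS)-3-hydroxy-6,8a-dimethyl-8-oxo-3-(propan-2-yl)-1,2,3,3a,4,5,8,8a-octahydroazulen-4-yl 3,4,5-trimethoxybenzoate
Conditions: IBX (2-iodoxybenzoic acid), DMSO/fluorobenzene, 70 °C
Reagents that add atoms: none
Why: IBX dehydrogenation of the ketone through its enol can go only toward C7 (C8a is quaternary), so it should introduce the C6=C7 double bond conjugated with C8=O and remove the undefined C6 centre.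

**Compound list**

1 | 3-methylbut-1-yne | CC(C)C#C | starting material
2 | lithium 3-methylbut-1-yn-1-ide | [Li]C#CC(C)C | intermediate
3 | 4-methylpent-2-yn-1-ol | CC(C)C#CCO | intermediate
4 | sodium alkenylalanate, five-membered ring O–Al–C(iPr)=CH–CH2 with two 2-methoxyethoxy groups on aluminium | COCCO[Al-]1(OCCOC)OCC=C1C(C)C.[Na+] | intermediate
5 | (2Z)-3-iodo-4-methylpent-2-en-1-ol | OC/C=C(\I)C(C)C | intermediate
6 | 2-methylbut-3-enoic acid (racemic) | C=CC(C)C(=O)O | starting material
7 | 1-(1H-imidazol-1-yl)-2-methylbut-3-en-1-one | C=CC(C)C(=O)n1ccnc1 | intermediate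
8 | N-methoxy-N,2-dimethylbut-3-enamide | C=CC(C)C(=O)N(C)OC | intermediate
9 | 4-(9-borabicyclo[3.3.1]nonan-9-yl)-N-methoxy-N,2-dimethylbutanamide | CON(C)C(=O)C(C)CCB1C2CCCC1CCC2 | intermediate
10 | (5E)-7-hydroxy-N-methoxy-N,2-dimethyl-5-(propan-2-yl)hept-5-enamide | OC/C=C(/C(C)C)CCC(C)C(=O)N(C)OC | intermediate
11 | 4-[(2R,3R)-3-(hydroxymethyl)-2-(propan-2-yl)oxiran-2-yl]-N-methoxy-N,2-dimethylbutanamide | CON(C)C(=O)C(C)CC[C@]1(C(C)C)O[C@@H]1CO | intermediate
12 | 4-[(2R,3S)-3-formyl-2-(propan-2-yl)oxiran-2-yl]-N-methoxy-N,2-dimethylbutanamide | CON(C)C(=O)C(C)CC[C@]1(C(C)C)O[C@@H]1C=O | intermediate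
13 | 4-[(2R,3R)-3-(1-hydroxyethyl)-2-(propan-2-yl)oxiran-2-yl]-N-methoxy-N,2-dimethylbutanamide | CON(C)C(=O)C(C)CC[C@]1(C(C)C)O[C@@H]1C(C)O | intermediate
14 | (2E)-7-[(2R,3R)-3-(1-hydroxyethyl)-2-(propan-2-yl)oxiran-2-yl]-5-methylhept-2-en-4-one | C/C=C/C(=O)C(C)CC[C@]1(C(C)C)O[C@@H]1C(C)O | intermediate
15 | (2E)-7-[(2R,3S)-3-acetyl-2-(propan-2-yl)oxiran-2-yl]-5-methylhept-2-en-4-one | C/C=C/C(=O)C(C)CC[C@]1(C(C)C)O[C@@H]1C(C)=O | intermediate
16 | (2R,3S)-2-[(5E)-3-methyl-4-(triethylsilyloxy)hepta-3,5-dien-1-yl]-2-(propan-2-yl)-3-[1-(triethylsilyloxy)ethenyl]oxirane | C/C=C/C(O[Si](CC)(CC)CC)=C(C)CC[C@]1(C(C)C)O[C@@H]1C(=C)O[Si](CC)(CC)CC | intermediate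
17 | (3R,3aR,8aS)-6,8a-dimethyl-3-(propan-2-yl)-3,8-bis(triethylsilyloxy)-2,3,3a,5,6,8a-hexahydroazulen-4(1H)-one | O=C1CC(C)C=C(O[Si](CC)(CC)CC)[C@@]2(C)CC[C@@](O[Si](CC)(CC)CC)(C(C)C)[C@H]12 | intermediate
18 | (3R,3aR,8aS)-3-hydroxy-6,8a-dimethyl-3-(propan-2-yl)octahydroazulene-4,8-dione | O=C1CC(C)CC(=O)[C@@]2(C)CC[C@@](O)(C(C)C)[C@H]12 | intermediate
19 | (3R,3aS,4S,8aS)-3,4-dihydroxy-6,8a-dimethyl-3-(propan-2-yl)-2,3,3a,4,5,6,7,8a-octahydroazulen-8(1H)-one | O[C@H]1CC(C)CC(=O)[C@@]2(C)CC[C@@](O)(C(C)C)[C@H]12 | intermediate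
20 | 3,4,5-trimethoxybenzoyl chloride | COc1cc(C(Cl)=O)cc(OC)c1OC | starting material
21 | (3R,3aS,4S,8aS)-3-hydroxy-6,8a-dimethyl-8-oxo-3-(propan-2-yl)decahydroazulen-4-yl 3,4,5-trimethoxybenzoate | COc1cc(C(=O)O[C@H]2CC(C)CC(=O)[C@@]3(C)CC[C@@](O)(C(C)C)[C@H]23)cc(OC)c1OC | intermediate
22 | (3R,3aS,4S,8aS)-3-hydroxy-6,8a-dimethyl-8-oxo-3-(propan-2-yl)-1,2,3,3a,4,5,8,8a-octahydroazulen-4-yl 3,4,5-trimethoxybenzoate | COc1cc(C(=O)O[C@H]2CC(C)=CC(=O)[C@@]3(C)CC[C@@](O)(C(C)C)[C@H]23)cc(OC)c1OC | target

**Count**

Total steps: 15. Longest linear sequence: 14 steps (steps 1, 2 and 4–15 from 3-methylbut-1-yne; step 3 is a one-step branch).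

**Steps most likely to fail**

Step 11. The silylated oxirane may ionise at its fully substituted carbon and undergo a 1,2-shift (semipinacol-type rearrangement) instead of forming the C3a–C8a bond. Bonding may also occur through the compact arrangement, which leads to cis ring fusion or to five-membered (3+2) closure. The fallback sets out from 15 and comes back at 17; it opens the oxirane before the cyclisation and generates the allyl cation by halide abstraction. Buffered chloride (LiCl, AcOH, THF) should open the α,β-epoxy ketone at the carbon next to the carbonyl with inversion to give the chlorohydrin (3R,4R,9E)-3-chloro-4-hydroxy-7-methyl-4-(propan-2-yl)undec-9-ene-2,8-dione F1. Kinetic enolisation with in-situ silylation (LiN(iPr)2, Et3SiCl, THF, −78 to 0 °C) should silylate the tertiary alkoxide and both ketones, the hindered chlorine-bearing methine not being deprotonated, to give the 2-silyloxyallyl chloride (3S,4R,9E)-3-chloro-7-methyl-4-(propan-2-yl)-2,4,8-tris(triethylsilyloxy)undeca-1,7,9-triene F2. AgOTf in CH2Cl2 at −78 °C then abstracts chloride to give a free 2-silyloxyallyl cation, a classical oxyallyl (4+3) partner, which the tethered silyloxydiene should trap to give 17. No oxirane is present at the ionisation stage, and C3a is then set by the preference of the C4 arm to lie trans to the isopropyl group in the ring-closing transition state.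

Step 13. The hindered tertiary hydroxyl may exchange onto boron too slowly, so that undirected hydride attack from the open face (anti to the angular methyl) gives the C4 epimer, or the β-hydroxy ketone may cleave by retro-aldol reaction. The fallback sets out from 17 and comes back at 22; it keeps the silyl groups and sets C4 under thermodynamic control. Dissolving-metal reduction of 17 (Li, liquid NH3, THF, t-BuOH, −78 °C), which favours the more stable equatorial alcohol of a hindered ring ketone and spares silyl ether and silyl enol ether, should give (3R,3aS,4S,8aS)-6,8a-dimethyl-3-(propan-2-yl)-3,8-bis(triethylsilyloxy)-1,2,3,3a,4,5,6,8a-octahydroazulen-4-ol F3. Acylation with 20 (Et3N, DMAP, CH2Cl2) gives (3R,3aS,4S,8aS)-6,8a-dimethyl-3-(propan-2-yl)-3,8-bis(triethylsilyloxy)-1,2,3,3a,4,5,6,8a-octahydroazulen-4-yl 3,4,5-trimethoxybenzoate F4. Saegusa–Ito oxidation of the retained silyl enol ether (Pd(OAc)2, MeCN, rt) gives (3R,3aS,4S,8aS)-6,8a-dimethyl-8-oxo-3-(propan-2-yl)-3-(triethylsilyloxy)-1,2,3,3a,4,5,8,8a-octahydroazulen-4-yl 3,4,5-trimethoxybenzoate F5, and HF·pyridine removes the tertiary silyl ether to give 22.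

Step 15. Enolisation next to the quaternary carbon may be sluggish, and hot IBX may over-oxidise (further dehydrogenation or oxidation at the doubly activated C5 methylene of the product). The fallback sets out from 21 and comes back at 22; it dehydrogenates in two stages through a silyl enol ether. LiN(SiMe3)2 and Me3SiCl (THF, −78 °C) should give (3R,3aS,4S,8aS)-6,8a-dimethyl-3-(propan-2-yl)-3,8-bis(trimethylsilyloxy)-1,2,3,3a,4,5,6,8a-octahydroazulen-4-yl 3,4,5-trimethoxybenzoate F6, with the enol ether toward C7 (the only enolisable side). Saegusa–Ito oxidation (Pd(OAc)2, MeCN, rt) gives (3R,3aS,4S,8aS)-6,8a-dimethyl-8-oxo-3-(propan-2-yl)-3-(trimethylsilyloxy)-1,2,3,3a,4,5,8,8a-octahydroazulen-4-yl 3,4,5-trimethoxybenzoate F7, and brief citric acid in MeOH cleaves the tertiary trimethylsilyl ether to give 22.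

**Further compounds**

F1 | step 11 | (3R,4R,9E)-3-chloro-4-hydroxy-7-methyl-4-(propan-2-yl)undec-9-ene-2,8-dione | C/C=C/C(=O)C(C)CC[C@@](O)(C(C)C)[C@H](C(C)=O)Cl
F2 | step 11 | (3S,4R,9E)-3-chloro-7-methyl-4-(propan-2-yl)-2,4,8-tris(triethylsilyloxy)undeca-1,7,9-triene | C/C=C/C(O[Si](CC)(CC)CC)=C(C)CC[C@@](O[Si](CC)(CC)CC)(C(C)C)[C@H](C(=C)O[Si](CC)(CC)CC)Cl
F3 | step 13 | (3R,3aS,4S,8aS)-6,8a-dimethyl-3-(propan-2-yl)-3,8-bis(triethylsilyloxy)-1,2,3,3a,4,5,6,8a-octahydroazulen-4-ol | O[C@H]1CC(C)C=C(O[Si](CC)(CC)CC)[C@@]2(C)CC[C@@](O[Si](CC)(CC)CC)(C(C)C)[C@H]12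
F4 | step 13 | (3R,3aS,4S,8aS)-6,8a-dimethyl-3-(propan-2-yl)-3,8-bis(triethylsilyloxy)-1,2,3,3a,4,5,6,8a-octahydroazulen-4-yl 3,4,5-trimethoxybenzoate | COc1cc(C(=O)O[C@H]2CC(C)C=C(O[Si](CC)(CC)CC)[C@@]3(C)CC[C@@](O[Si](CC)(CC)CC)(C(C)C)[C@H]23)cc(OC)c1OC
F5 | step 13 | (3R,3aS,4S,8aS)-6,8a-dimethyl-8-oxo-3-(propan-2-yl)-3-(triethylsilyloxy)-1,2,3,3a,4,5,8,8a-octahydroazulen-4-yl 3,4,5-trimethoxybenzoate | COc1cc(C(=O)O[C@H]2CC(C)=CC(=O)[C@@]3(C)CC[C@@](O[Si](CC)(CC)CC)(C(C)C)[C@H]23)cc(OC)c1OC
F6 | step 15 | (3R,3aS,4S,8aS)-6,8a-dimethyl-3-(propan-2-yl)-3,8-bis(trimethylsilyloxy)-1,2,3,3a,4,5,6,8a-octahydroazulen-4-yl 3,4,5-trimethoxybenzoate | COc1cc(C(=O)O[C@H]2CC(C)C=C(O[Si](C)(C)C)[C@@]3(C)CC[C@@](O[Si](C)(C)C)(C(C)C)[C@H]23)cc(OC)c1OC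
F7 | step 15 | (3R,3aS,4S,8aS)-6,8a-dimethyl-8-oxo-3-(propan-2-yl)-3-(trimethylsilyloxy)-1,2,3,3a,4,5,8,8a-octahydroazulen-4-yl 3,4,5-trimethoxybenzoate | COc1cc(C(=O)O[C@H]2CC(C)=CC(=O)[C@@]3(C)CC[C@@](O[Si](C)(C)C)(C(C)C)[C@H]23)cc(OC)c1OC
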